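Assumption: pterocarpan numbering is used; the SMILES decodes to the cis-fused (6aS,11aS) enantiomer. One enantiomer of TRIP is used in step 7, but which hand of the acid gives this series cannot be predicted and is fixed by the first run (the mirror-image acid gives the mirror-image product).

## Retrosynthetic overview

1. Target ⇒ acyclic (Z)-2-aryl-3-(2-hydroxyaryl)allyl alcohol: one chiral-acid operation closes ring B (dehydration, oxa-6π) and ring C (face-selective protonation, then O-addition), setting C6a and C11a.
2. (Z)-Allyl alcohol ⇒ 3-(2-hydroxyaryl)coumarin (hydride opens the lactone and removes the pivalate).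
3. Coumarin ⇒ chroman salicylaldehyde + 6-methoxybenzofuran-2(3H)-one (Knoevenagel/translactonisation makes the C6a–C11a bond).
4. Chroman salicylaldehyde ⇒ 2,4,6-trihydroxybenzaldehyde via its 4-O-pivalate and isoprene (the pivalate forces ring E onto O-2); the lactone ⇒ paeonol (Willgerodt–Kindler).
5. Ring order: E (step 2) → temporary lactone ring (step 5, opened in step 6) → B and C together (step 7).

## Route

Step 1
Reactants: 1 phloroglucinaldehyde (2,4,6-trihydroxybenzaldehyde)
Product: 2 4-formyl-3,5-dihydroxyphenyl pivalate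
Conditions: PivCl (1.0 equiv), Et3N (1.1 equiv), THF, −20 → 0 °C
Reagents that add atoms: pivaloyl chloride, CC(C)(C)C(=O)Cl
Why: the 4-OH is the most acidic and the only non-chelated hydroxyl, so one equivalent of base gives the 4-phenoxide, which is acylated selectively (regioselective O-acylation).

Step 2
Reactants: 2 4-formyl-3,5-dihydroxyphenyl pivalate; 3 isoprene
Product: 4 8-formyl-7-hydroxy-2,2-dimethylchroman-5-yl pivalate
Conditions: isoprene (1.3 equiv), 85% H3PO4, xylene, 30–35 °C
Reagents that add atoms: none
Why: acid-catalysed Friedel–Crafts prenylation at C-3 followed by Markovnikov hydroalkoxylation (Ahluwalia-type [3+3] chroman annulation); C-3 lies between OH-2 and the acylated O-4, so ring E can only close onto O-2, leaving the other ortho OH next to the aldehyde.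

Step 3
Reactants: 5 paeonol (1-(2-hydroxy-4-methoxyphenyl)ethanone)
Product: 6 2-(2-hydroxy-4-methoxyphenyl)-1-(morpholin-4-yl)ethanethione
Conditions: S8, morpholine (3 equiv), 130 °C
Reagents that add atoms: sulfur, S1SSSSSSS1; morpholine, C1COCCN1
Why: Willgerodt–Kindler reaction moves the carbonyl oxidation level to the terminal carbon and gives the ArCH2–C(=S)N unit; the free phenol and the aryl methyl ether tolerate the conditions.

Step 4
Reactants: 6 2-(2-hydroxy-4-methoxyphenyl)-1-(morpholin-4-yl)ethanethione
Product: 8 lactone 6-methoxybenzofuran-2(3H)-one, via arylacetic acid 7 (not isolated)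
Conditions: 10% aq NaOH, EtOH, reflux; HCl to pH 1; then TsOH (cat.), PhMe, reflux (Dean–Stark)
Reagents that add atoms: sodium hydroxide, [Na+].[OH-]
Why: thioamide hydrolysis gives (2-hydroxy-4-methoxyphenyl)acetic acid, which lactonises with its ortho phenol on azeotropic dehydration (hydrolysis, then lactonisation).

Step 5
Reactants: 4 8-formyl-7-hydroxy-2,2-dimethylchroman-5-yl pivalate; 8 lactone 6-methoxybenzofuran-2(3H)-one
Product: 10 coumarin 3-(2-hydroxy-4-methoxyphenyl)-7-(pivaloyloxy)coumarin bearing a 2,2-dimethyl-3,4-dihydro-2H-pyran ring fused at C5–C6 (ring O on C5), via benzylidene lactone 9 (not isolated)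
Conditions: Et3N (1.5 equiv), MeCN, 70 °C, Ar
Reagents that add atoms: none
Why: Knoevenagel condensation of the acidic lactone CH2 with the aldehyde, then intramolecular transesterification by the only phenol ortho to the aldehyde opens the five-membered lactone and closes the six-membered one (domino Knoevenagel/translactonisation); this forms the C6a–C11a bond and frees the 2'-OH.

Step 6
Reactants: 10 coumarin (as named in step 5)
Product: 11 (Z)-3-(5,7-dihydroxy-2,2-dimethylchroman-8-yl)-2-(2-hydroxy-4-methoxyphenyl)prop-2-en-1-ol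
Conditions: LiAlH4 (5 equiv), THF, −10 → 0 °C; Rochelle salt/NH4Cl (pH 7); crude used at once under Ar
Reagents that add atoms: none
Why: 1,2-reduction of the α,β-unsaturated lactone gives the allylic alcohol and the phenol with the Z geometry inherited from the coumarin ring, and the aryl pivalate is cleaved reductively in the same pot (hydride reduction of lactone and ester).

Step 7
Reactants: 11 (Z)-3-(5,7-dihydroxy-2,2-dimethylchroman-8-yl)-2-(2-hydroxy-4-methoxyphenyl)prop-2-en-1-ol
Product: 15 (6aS,11aS)-3-hydroxy-9-methoxypterocarpan with a 2,2-dimethyl-dihydropyran ring across O-1/C-2 (target CNP0207547.1), via vinyl ortho-quinone methide 12 (not isolated), via isoflav-3-ene 13 (not isolated), via para-quinone methide 14 (not isolated)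
Conditions: the appropriate TRIP enantiomer (10 mol %), 4 Å MS, PhMe (0.02 M), 0 °C → rt, Ar
Reagents that add atoms: none
Why: Proposed new method: the acid ionises the allylic C–OH (a vinylogous 2,4,6-trioxygenated benzylic alcohol) to the Z-configured vinyl ortho-quinone methide 12, which closes by oxa-6π electrocyclisation to isoflav-3-ene 13 (ring B); the same acid, hydrogen-bonded to the 2'-OH, then protonates C-6a of this electron-rich 4-hydroxystyrene face-selectively to give para-quinone methide 14 (this sets C-6a), and 5-exo oxa-1,6-addition of the 2'-OH closes ring C, with C-11a following from C-6a because only the cis fusion is strain-free; the closest known chemistry is the acid-mediated cyclodehydration of (Z)-2-hydroxycinnamyl alcohols to 2H-chromenes, the acid-catalysed racemic closure of 2'-hydroxyisoflav-3-enes and isoflavan-4-ols to cis-pterocarpans, and chiral phosphoric acid catalysed asymmetric additions to quinone methides generated by protonation of vinylphenols (asymmetric Brønsted acid hydroalkoxylation).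

## Compound list

1 | 2,4,6-trihydroxybenzaldehyde | O=Cc1c(O)cc(O)cc1O | starting material
2 | 4-formyl-3,5-dihydroxyphenyl pivalate | CC(C)(C)C(=O)Oc1cc(O)c(C=O)c(O)c1 | intermediate
3 | isoprene | C=CC(C)=C | starting material
4 | 8-formyl-7-hydroxy-2,2-dimethylchroman-5-yl pivalate | CC1(C)CCc2c(OC(=O)C(C)(C)C)cc(O)c(C=O)c2O1 | intermediate
5 | paeonol, 1-(2-hydroxy-4-methoxyphenyl)ethanone | CC(=O)c1ccc(OC)cc1O | starting material
6 | 2-(2-hydroxy-4-methoxyphenyl)-1-(morpholin-4-yl)ethanethione | S=C(Cc1ccc(OC)cc1O)N1CCOCC1 | intermediate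
7 | (2-hydroxy-4-methoxyphenyl)acetic acid | OC(=O)Cc1ccc(OC)cc1O | intermediate
8 | 6-methoxybenzofuran-2(3H)-one | O=C1Cc2ccc(OC)cc2O1 | intermediate
9 | (Z)-benzylidene lactone: 7-hydroxy-2,2-dimethyl-8-[(6-methoxy-2-oxobenzofuran-3(2H)-ylidene)methyl]chroman-5-yl pivalate | O=C1Oc2cc(OC)ccc2/C1=C/c1c(O)cc(OC(=O)C(C)(C)C)c2CCC(C)(C)Oc12 | intermediate
10 | 3-(2-hydroxy-4-methoxyphenyl)-7-(pivaloyloxy)coumarin with a 2,2-dimethyl-3,4-dihydro-2H-pyran ring fused at C5–C6 (ring O on C5) | O=C1Oc2cc(OC(=O)C(C)(C)C)c3CCC(C)(C)Oc3c2C=C1c1ccc(OC)cc1O | intermediate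
11 | (Z)-3-(5,7-dihydroxy-2,2-dimethylchroman-8-yl)-2-(2-hydroxy-4-methoxyphenyl)prop-2-en-1-ol | OC/C(c1ccc(OC)cc1O)=C\c1c(O)cc(O)c2CCC(C)(C)Oc12 | intermediate
12 | (Z)-vinyl ortho-quinone methide: 5-hydroxy-8-[2-(2-hydroxy-4-methoxyphenyl)prop-2-en-1-ylidene]-2,2-dimethyl-3,4-dihydro-2H-chromen-7(8H)-one | O=C1C=C(O)C2=C(OC(C)(C)CC2)/C1=C/C(=C)c1ccc(OC)cc1O | intermediate
13 | isoflav-3-ene: 3-(2-hydroxy-4-methoxyphenyl)-2H-chromen-7-ol with a 2,2-dimethyl-3,4-dihydro-2H-pyran ring fused at C5–C6 (ring O on C5) | Oc1cc2OCC(c3ccc(OC)cc3O)=Cc2c2OC(C)(C)CCc12 | intermediate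
14 | (3S)-para-quinone methide: the 7-oxo, C4=C4a-exocyclic tautomer of 13 protonated at C-3 | O=C1C=C2OC[C@H](c3ccc(OC)cc3O)C=C2C2=C1CCC(C)(C)O2 | intermediate
15 | (6aS,11aS)-3-hydroxy-9-methoxypterocarpan with O-1 and C-2 joined by C(CH3)2CH2CH2 (cis-fused; CNP0207547.1) | COc1ccc2c(c1)O[C@@H]1c3c(cc(O)c4c3OC(C)(C)CC4)OC[C@H]21 | target

## Step count and risk

Total steps: 7. Longest linear sequence: 5 steps (steps 1, 2, 5, 6, 7; the paeonol branch, steps 3, 4, 5, 6, 7, is equally long).

Steps most likely to fail:

Step 7. The asymmetric version has no direct precedent, so the enantioselectivity is uncertain. The 2'-OH may also intercept the allyl cation before ring B closes, leaking to 3-methylene-dihydrobenzofuran and then benzofuran by-products. Fallback: start from 11 and treat it with catalytic PPTS in CH2Cl2, which gives only the achiral isoflav-3-ene 13, now isolated. Hydrogenate 13 with a chiral Ir–P,N catalyst (the method used for 3-aryl-2H-chromenes in equol syntheses) to the (3S)-isoflavan F1. Oxidise F1 with DDQ (1 equiv, dioxane, 10 °C); benzylic hydride abstraction para to the free phenol gives para-quinone methide 14, where the fallback rejoins the route, and 14 closes to 15 with C-6a untouched.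

Step 6. Hydride may over-reduce the cinnamyl system, and the very electron-rich tetraol 11 may cyclise or oxidise during work-up. Fallback: start from 10 and reduce only to the lactol level with DIBAL-H (CH2Cl2, −78 °C, cold quench), which also cleaves the pivalate and gives the 2H-chromen-2-ol lactol F3. Treat F3 with the same chiral acid and a Hantzsch ester; it ionises to the isoflavylium ion F4 (as its chiral phosphate ion pair), and hydride transfer to C-2 gives 13 in the flask, where the fallback rejoins the route and continues to 15 as in step 7. Ring B is never opened in this variant, so the benzofuran leak named under step 7 cannot occur.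

Step 2. The ring is deactivated by the aldehyde and the ester, so conversion may be low, and a second annulation at the remaining OH competes. Fallback: start from 2 and condense it with 3-methylbut-2-enal (ethylenediamine diacetate cat., PhMe, 90 °C). C-alkylation at C-3 and oxa-6π closure onto O-2 give the 2H-chromene aldehyde 8-formyl-7-hydroxy-2,2-dimethyl-2H-chromen-5-yl pivalate F2. Hydrogenate its ring double bond (H2, Wilkinson's catalyst, EtOAc, which spares the aldehyde and the ester) to rejoin the route at 4.

Further compounds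
F1 | step 7 | (3S)-isoflavan: (3S)-3-(2-hydroxy-4-methoxyphenyl)chroman-7-ol with a 2,2-dimethyl-3,4-dihydro-2H-pyran ring fused at C5–C6 (ring O on C5) | Oc1cc2OC[C@H](c3ccc(OC)cc3O)Cc2c2OC(C)(C)CCc12
F2 | step 2 | 8-formyl-7-hydroxy-2,2-dimethyl-2H-chromen-5-yl pivalate | CC1(C)C=Cc2c(OC(=O)C(C)(C)C)cc(O)c(C=O)c2O1
F3 | step 6 | lactol: 3-(2-hydroxy-4-methoxyphenyl)-2H-chromene-2,7-diol with a 2,2-dimethyl-3,4-dihydro-2H-pyran ring fused at C5–C6 (ring O on C5) | OC1Oc2cc(O)c3CCC(C)(C)Oc3c2C=C1c1ccc(OC)cc1O
F4 | step 6 | isoflavylium ion: 7-hydroxy-3-(2-hydroxy-4-methoxyphenyl)chromenylium with the same fused dimethyl-dihydropyran ring | Oc1cc2[o+]cc(-c3ccc(OC)cc3O)cc2c2OC(C)(C)CCc12
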